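Ring B is disconnected at its C2–C3 and C4–C5 bonds into a 5-alkenylpyran-2-one and a prenyl-substituted silyl ynol ether. The key step exploits the substitution pattern of ring B, in which the prenyl carbon C3 and the oxygen-bearing carbon C4 are adjacent and C4 lies para to the enone carbon C1. One thermal inverse-demand [4+2] addition across pyranone C3/C6, followed by loss of CO2, should build the whole arene with all three substituents in place and without oxidant. Its precursor is the complete ring A enone, bis-silylated and already joined through the (E)-alkene to C5 of pyran-2-one.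

Key step: step 12

Remark: the target has no stereocentre. Its only stereochemical element, the (E)-enone, is set in the Heck coupling, and the carbinol centre made by the vinyl Grignard addition is racemic and is removed by the following oxidation. All three phenols are carried as silyl ethers so that the ynol ether meets no acidic OH and the last step needs fluoride only.

Step 1
Reactants: 1 resorcinol
Product: 2 1,3-bis(methoxymethoxy)benzene
Conditions: MOMCl, iPr2NEt, CH2Cl2, 0 °C → rt
Reagents that add atoms: chloromethyl methyl ether, COCCl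
Why: Williamson-type O-alkylation of both phenols with the reactive α-chloro ether installs two acetal groups that direct the ortho-lithiations of steps 2 and 3.

Step 2
Reactants: 2 1,3-bis(methoxymethoxy)benzene; 3 prenyl bromide (1-bromo-3-methylbut-2-ene)
Product: 5 1,3-bis(methoxymethoxy)-2-(3-methylbut-2-en-1-yl)benzene, via aryllithium 4 (not isolated)
Conditions: n-BuLi, THF, 0 °C; CuI (10 mol %), then 3, −78 °C → rt
Reagents that add atoms: none
Why: Directed ortho-metalation removes the proton flanked by both methoxymethoxy groups, and copper-mediated SN2 allylation of the aryl anion with the primary allylic bromide should give the linear prenyl arene.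

Step 3
Reactants: 5 1,3-bis(methoxymethoxy)-2-(3-methylbut-2-en-1-yl)benzene
Product: 7 2,4-bis(methoxymethoxy)-3-(3-methylbut-2-en-1-yl)benzaldehyde, via aryllithium 6 (not isolated)
Conditions: n-BuLi, TMEDA, THF, 0 °C; DMF, −78 °C → rt; H2O
Reagents that add atoms: N,N-dimethylformamide, CN(C)C=O
Why: A second directed ortho-metalation next to a methoxymethoxy group (C4 and C6 are equivalent) followed by formylation of the aryllithium with DMF places the carbonyl carbon of ring A.

Step 4
Reactants: 7 2,4-bis(methoxymethoxy)-3-(3-methylbut-2-en-1-yl)benzaldehyde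
Product: 8 2,4-dihydroxy-3-(3-methylbut-2-en-1-yl)benzaldehyde
Conditions: HCl (3 M aq), MeOH, 50 °C
Reagents that add atoms: none
Why: Acid-catalysed acetal exchange with methanol cleaves both methoxymethyl ethers; short, monitored heating limits acid-induced chroman formation, and placing the only acidic deprotection at this early stage keeps acid away from all later intermediates.

Step 5
Reactants: 8 2,4-dihydroxy-3-(3-methylbut-2-en-1-yl)benzaldehyde
Product: 9 2,4-bis(tert-butyldimethylsilyloxy)-3-(3-methylbut-2-en-1-yl)benzaldehyde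
Conditions: TBSOTf, 2,6-lutidine, CH2Cl2, 0 °C → rt
Reagents that add atoms: tert-butyldimethylsilyl trifluoromethanesulfonate, CC(C)(C)[Si](C)(C)OS(=O)(=O)C(F)(F)F
Why: O-Silylation with the silyl triflate is reactive enough to cap the hydrogen-bonded, doubly flanked C2 hydroxyl as well as the C4 hydroxyl, giving protection that fluoride alone removes.

Step 6
Reactants: 9 2,4-bis(tert-butyldimethylsilyloxy)-3-(3-methylbut-2-en-1-yl)benzaldehyde; 10 vinylmagnesium bromide
Product: 11 racemic 1-[2,4-bis(tert-butyldimethylsilyloxy)-3-(3-methylbut-2-en-1-yl)phenyl]prop-2-en-1-ol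
Conditions: THF, −78 °C; aq NH4Cl, −78 °C
Reagents that add atoms: none
Why: Grignard 1,2-addition to the aldehyde gives the allylic alcohol; the carbinol centre forms without control and is erased in step 7, and the cold quench of the magnesium alkoxide avoids O-to-O silyl migration.

Step 7
Reactants: 11 racemic 1-[2,4-bis(tert-butyldimethylsilyloxy)-3-(3-methylbut-2-en-1-yl)phenyl]prop-2-en-1-ol
Product: 12 1-[2,4-bis(tert-butyldimethylsilyloxy)-3-(3-methylbut-2-en-1-yl)phenyl]prop-2-en-1-one
Conditions: MnO2 (activated, excess), CH2Cl2, rt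
Reagents that add atoms: none
Why: MnO2 oxidation is selective for the doubly activated (allylic and benzylic) alcohol and runs under neutral conditions that spare the silyl ethers and the prenyl group; the aryl vinyl ketone should be used at once.

Step 8
Reactants: 13 coumalic acid
Product: 14 5-bromo-2H-pyran-2-one
Conditions: NBS, LiOAc (cat.), MeCN–H2O, rt
Reagents that add atoms: N-bromosuccinimide, O=C1CCC(=O)N1Br
Why: Hunsdiecker-type bromodecarboxylation: ipso attack of electrophilic bromine at C5 of the enol-lactone alkene, assisted by the ring oxygen, then loss of CO2 restores the pyranone with bromine in place of the carboxyl group.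

Step 9
Reactants: 14 5-bromo-2H-pyran-2-one; 12 1-[2,4-bis(tert-butyldimethylsilyloxy)-3-(3-methylbut-2-en-1-yl)phenyl]prop-2-en-1-one
Product: 15 5-[(E)-3-[2,4-bis(tert-butyldimethylsilyloxy)-3-(3-methylbut-2-en-1-yl)phenyl]-3-oxoprop-1-en-1-yl]-2H-pyran-2-one
Conditions: Pd(OAc)2 (5 mol %), P(o-tol)3 (10 mol %), Et3N, BHT (cat.), MeCN, 70 °C
Reagents that add atoms: none
Why: Mizoroki–Heck coupling: oxidative addition into the vinylic C5–Br bond, insertion at the unsubstituted terminus of the vinyl ketone and syn β-hydride elimination should give the (E)-alkene, with a tertiary amine base that leaves the aryl silyl ethers intact.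

Step 10
Reactants: 3 prenyl bromide (1-bromo-3-methylbut-2-ene); 16 ethynylmagnesium bromide
Product: 17 5-methylhex-4-en-1-yne
Conditions: CuCl (5 mol %), THF, 0 °C → rt
Reagents that add atoms: none
Why: Copper-catalysed coupling of the alkynyl Grignard reagent with the primary allylic bromide (SN2 at the unhindered carbon) gives the skipped enyne; excess Grignard reagent suppresses double alkylation, and the volatile product is best carried on as a distilled solution.

Step 11
Reactants: 17 5-methylhex-4-en-1-yne
Product: 20 triisopropyl[(5-methylhex-4-en-1-yn-1-yl)oxy]silane, via lithium acetylide 18 (not isolated), via lithium ynolate 19 (not isolated)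
Conditions: n-BuLi, THF, −78 °C; LiOOtBu (from tBuOOH, LiN(SiMe3)2, THF, −78 °C), −78 → 0 °C; TIPSOTf, −78 → 0 °C
Reagents that add atoms: tert-butyl hydroperoxide, CC(C)(C)OO; triisopropylsilyl trifluoromethanesulfonate, CC(C)[Si](OS(=O)(=O)C(F)(F)F)(C(C)C)C(C)C
Why: Electrophilic oxygenation of the acetylide by lithium tert-butyl peroxide gives the ynolate, and the bulky silyl triflate traps it on oxygen, not carbon, to give an isolable silyl ynol ether.

Step 12
Reactants: 15 5-[(E)-3-[2,4-bis(tert-butyldimethylsilyloxy)-3-(3-methylbut-2-en-1-yl)phenyl]-3-oxoprop-1-en-1-yl]-2H-pyran-2-one; 20 triisopropyl[(5-methylhex-4-en-1-yn-1-yl)oxy]silane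
Product: 22 kanzonol C tris(silyl) ether (E)-1-[2,4-bis(tert-butyldimethylsilyloxy)-3-(3-methylbut-2-en-1-yl)phenyl]-3-[3-(3-methylbut-2-en-1-yl)-4-(triisopropylsilyloxy)phenyl]prop-2-en-1-one, via bridged lactone 21 (not isolated)
Conditions: 20 (2.5 equiv), BHT (cat.), toluene, 100 °C, sealed tube
Reagents that add atoms: none
Why: The pyranone is the electron-poor 4π partner and the silyl ynol ether the electron-rich 2π partner, so an asynchronous inverse-demand [4+2] cycloaddition is expected in which the nucleophilic prenyl-bearing alkyne carbon bonds to pyranone C6 (β-carbon of the enol lactone and δ-terminus of the C6=C5–CH=CH–C=O dienone) and the oxygen-bearing carbon bonds to C3, giving bridged lactone 21. Retro-[4+2] loss of CO2 from this 2-oxabicyclo[2.2.2]octadienone should then deliver the benzene ring directly at the arene oxidation level. The closest known reaction type is the cycloaddition of coumalates and related 5-acceptor pyran-2-ones with ynamines, alkynyl ethers or ketene acetals, which gives para-donor-substituted arenes after CO2 extrusion. Ring B is closed by one [4+2] cycloaddition across the two termini of the cyclic diene (both new σ-bonds, ring B C2–C3 and C4–C5, form on the same face in one event), followed by cycloreversion. No stereocentre is created in the product, since the two bridgehead centres of 21 vanish with CO2 and the (E)-enone is a spectator. The step needs regioselectivity (oxygen para and prenyl meta to the enone arm), secured by pairing the polarised ynol ether with the most electrophilic pyranone carbon C6, and chemoselectivity for the s-cis-locked diene over the β-substituted enone, secured by running without any Lewis acid and by the bulky ortho-silyloxy group that shields the ketone.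

Step 13
Reactants: 22 kanzonol C tris(silyl) ether
Product: 23 kanzonol C
Conditions: Bu4NF, AcOH, THF, 0 °C → rt
Reagents that add atoms: none
Why: Fluoride-induced desilylation cleaves the three aryl silyl ethers, and the acetic acid buffer keeps the phenols protonated so that neither oxa-Michael closure of the 2'-hydroxychalcone to a flavanone nor any reaction of the prenyl groups is expected.

Compound list
1 | resorcinol | Oc1cccc(O)c1 | starting material
2 | 1,3-bis(methoxymethoxy)benzene | COCOc1cccc(OCOC)c1 | intermediate
3 | prenyl bromide (1-bromo-3-methylbut-2-ene) | CC(C)=CCBr | starting material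
4 | [2,6-bis(methoxymethoxy)phenyl]lithium | [Li]c1c(OCOC)cccc1OCOC | intermediate
5 | 1,3-bis(methoxymethoxy)-2-(3-methylbut-2-en-1-yl)benzene | COCOc1cccc(OCOC)c1CC=C(C)C | intermediate
6 | [2,4-bis(methoxymethoxy)-3-(3-methylbut-2-en-1-yl)phenyl]lithium | [Li]c1ccc(OCOC)c(CC=C(C)C)c1OCOC | intermediate
7 | 2,4-bis(methoxymethoxy)-3-(3-methylbut-2-en-1-yl)benzaldehyde | COCOc1ccc(C=O)c(OCOC)c1CC=C(C)C | intermediate
8 | 2,4-dihydroxy-3-(3-methylbut-2-en-1-yl)benzaldehyde | CC(C)=CCc1c(O)ccc(C=O)c1O | intermediate
9 | 2,4-bis(tert-butyldimethylsilyloxy)-3-(3-methylbut-2-en-1-yl)benzaldehyde | CC(C)=CCc1c(O[Si](C)(C)C(C)(C)C)ccc(C=O)c1O[Si](C)(C)C(C)(C)C | intermediate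
10 | vinylmagnesium bromide | C=C[Mg]Br | starting material
11 | racemic 1-[2,4-bis(tert-butyldimethylsilyloxy)-3-(3-methylbut-2-en-1-yl)phenyl]prop-2-en-1-ol | C=CC(O)c1ccc(O[Si](C)(C)C(C)(C)C)c(CC=C(C)C)c1O[Si](C)(C)C(C)(C)C | intermediate
12 | 1-[2,4-bis(tert-butyldimethylsilyloxy)-3-(3-methylbut-2-en-1-yl)phenyl]prop-2-en-1-one | C=CC(=O)c1ccc(O[Si](C)(C)C(C)(C)C)c(CC=C(C)C)c1O[Si](C)(C)C(C)(C)C | intermediate
13 | coumalic acid (2-oxo-2H-pyran-5-carboxylic acid) | O=C(O)C1=COC(=O)C=C1 | starting material
14 | 5-bromo-2H-pyran-2-one | O=C1C=CC(Br)=CO1 | intermediate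
15 | 5-[(E)-3-[2,4-bis(tert-butyldimethylsilyloxy)-3-(3-methylbut-2-en-1-yl)phenyl]-3-oxoprop-1-en-1-yl]-2H-pyran-2-one | O=C1C=CC(/C=C/C(=O)c2ccc(O[Si](C)(C)C(C)(C)C)c(CC=C(C)C)c2O[Si](C)(C)C(C)(C)C)=CO1 | intermediate
16 | ethynylmagnesium bromide | C#C[Mg]Br | starting material
17 | 5-methylhex-4-en-1-yne | CC(C)=CCC#C | intermediate
18 | (5-methylhex-4-en-1-yn-1-yl)lithium | CC(C)=CCC#C[Li] | intermediate
19 | lithium 5-methylhex-4-en-1-yn-1-olate | CC(C)=CCC#C[O-].[Li+] | intermediate
20 | triisopropyl[(5-methylhex-4-en-1-yn-1-yl)oxy]silane | CC(C)=CCC#CO[Si](C(C)C)(C(C)C)C(C)C | intermediate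
21 | racemic 2-oxabicyclo[2.2.2]octa-5,7-dien-3-one with triisopropylsilyloxy at C5, 3-methylbut-2-en-1-yl at C6 and the (E)-3-[2,4-bis(tert-butyldimethylsilyloxy)-3-(3-methylbut-2-en-1-yl)phenyl]-3-oxoprop-1-en-1-yl arm at C7 | O=C1OC2C(CC=C(C)C)=C(O[Si](C(C)C)(C(C)C)C(C)C)C1C=C2/C=C/C(=O)c3ccc(O[Si](C)(C)C(C)(C)C)c(CC=C(C)C)c3O[Si](C)(C)C(C)(C)C | intermediate
22 | kanzonol C tris(silyl) ether, (E)-1-[2,4-bis(tert-butyldimethylsilyloxy)-3-(3-methylbut-2-en-1-yl)phenyl]-3-[3-(3-methylbut-2-en-1-yl)-4-(triisopropylsilyloxy)phenyl]prop-2-en-1-one | CC(C)=CCc1cc(/C=C/C(=O)c2ccc(O[Si](C)(C)C(C)(C)C)c(CC=C(C)C)c2O[Si](C)(C)C(C)(C)C)ccc1O[Si](C(C)C)(C(C)C)C(C)C | intermediate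
23 | kanzonol C, (E)-1-[2,4-dihydroxy-3-(3-methylbut-2-en-1-yl)phenyl]-3-[4-hydroxy-3-(3-methylbut-2-en-1-yl)phenyl]prop-2-en-1-one | CC(C)=CCc1cc(/C=C/C(=O)c2ccc(O)c(CC=C(C)C)c2O)ccc1O | target

Total step count: 13.
Longest linear sequence: 10 steps (1 → 2 → 5 → 7 → 8 → 9 → 11 → 12 → 15 → 22 → 23; steps 1–7, 9, 12 and 13).

Steps most likely to fail

Step 12. The cycloaddition may be slower than the thermal 1,3-silyl shift of the ynol ether to a silylketene, or the ynol ether may be consumed by addition to the enone, so that ring B is never closed. The fallback sets out from compounds 3 and 12 and comes back to the route at compound 22; it brings ring B in preformed instead of building it. Commercial 4-iodophenol would be converted into its sodium salt (NaH, toluene) and C-alkylated at the ortho position with prenyl bromide 3 to give 4-iodo-2-(3-methylbut-2-en-1-yl)phenol F1. Silylation (TIPSCl, imidazole, DMF) would give triisopropyl[4-iodo-2-(3-methylbut-2-en-1-yl)phenoxy]silane F2. A Mizoroki–Heck coupling of F2 with aryl vinyl ketone 12 (Pd(OAc)2, P(o-tol)3, Et3N, MeCN, 60 °C) should then give 22 directly, and step 13 follows unchanged.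

Step 9. The aryl vinyl ketone may oligomerise, or the bromopyranone may be opened by the amine base, faster than the palladium catalyst turns over. The fallback sets out from compounds 9 and 14 and comes back at compound 15; the alkene is carried by a vinylstannane and joined by Stille coupling. (E)-1,2-Bis(tributylstannyl)ethene would be converted with n-BuLi (THF, −78 °C) into (E)-2-(tributylstannyl)vinyllithium and added to aldehyde 9, with a cold quench, to give racemic (E)-1-[2,4-bis(tert-butyldimethylsilyloxy)-3-(3-methylbut-2-en-1-yl)phenyl]-3-(tributylstannyl)prop-2-en-1-ol F3. MnO2 oxidation would give (E)-1-[2,4-bis(tert-butyldimethylsilyloxy)-3-(3-methylbut-2-en-1-yl)phenyl]-3-(tributylstannyl)prop-2-en-1-one F4. Stille coupling of F4 with 14 (Pd(PPh3)4, CuI, DMF, 40 °C) should give 15 with retention of the (E)-geometry.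

Step 11. Oxygen transfer to the acetylide may be incomplete, the skipped enyne may isomerise under the basic conditions, the ynolate may be silylated at carbon, or the ynol ether may hydrolyse during isolation. The fallback sets out from compounds 3 and 15 and comes back at compound 23; the two ring carbons are delivered at the carboxylic acid oxidation level as a ketene bis(silyl) acetal. Dilithioacetate (AcOH, 2 equiv LiN(iPr)2, THF) would be alkylated with 3 to give 5-methylhex-4-enoic acid F5. Double deprotonation and silylation (LiN(iPr)2, Me3SiCl, THF, −78 °C) would give 1,1-bis(trimethylsilyloxy)-5-methylhexa-1,4-diene F6. Heating F6 with pyranone 15 in toluene should give, by the same inverse-demand cycloaddition, loss of CO2 and elimination of trimethylsilanol, (E)-1-[2,4-bis(tert-butyldimethylsilyloxy)-3-(3-methylbut-2-en-1-yl)phenyl]-3-[3-(3-methylbut-2-en-1-yl)-4-(trimethylsilyloxy)phenyl]prop-2-en-1-one F7. The conditions of step 13 would convert F7 into 23.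

Further compounds
F1 | step 12 | 4-iodo-2-(3-methylbut-2-en-1-yl)phenol | CC(C)=CCc1cc(I)ccc1O
F2 | step 12 | triisopropyl[4-iodo-2-(3-methylbut-2-en-1-yl)phenoxy]silane | CC(C)=CCc1cc(I)ccc1O[Si](C(C)C)(C(C)C)C(C)C
F3 | step 9 | racemic (E)-1-[2,4-bis(tert-butyldimethylsilyloxy)-3-(3-methylbut-2-en-1-yl)phenyl]-3-(tributylstannyl)prop-2-en-1-ol | CCCC[Sn](CCCC)(CCCC)/C=C/C(O)c1ccc(O[Si](C)(C)C(C)(C)C)c(CC=C(C)C)c1O[Si](C)(C)C(C)(C)C
F4 | step 9 | (E)-1-[2,4-bis(tert-butyldimethylsilyloxy)-3-(3-methylbut-2-en-1-yl)phenyl]-3-(tributylstannyl)prop-2-en-1-one | CCCC[Sn](CCCC)(CCCC)/C=C/C(=O)c1ccc(O[Si](C)(C)C(C)(C)C)c(CC=C(C)C)c1O[Si](C)(C)C(C)(C)C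
F5 | step 11 | 5-methylhex-4-enoic acid | CC(C)=CCCC(=O)O
F6 | step 11 | 1,1-bis(trimethylsilyloxy)-5-methylhexa-1,4-diene | CC(C)=CCC=C(O[Si](C)(C)C)O[Si](C)(C)C
F7 | step 11 | (E)-1-[2,4-bis(tert-butyldimethylsilyloxy)-3-(3-methylbut-2-en-1-yl)phenyl]-3-[3-(3-methylbut-2-en-1-yl)-4-(trimethylsilyloxy)phenyl]prop-2-en-1-one | CC(C)=CCc1cc(/C=C/C(=O)c2ccc(O[Si](C)(C)C(C)(C)C)c(CC=C(C)C)c2O[Si](C)(C)C(C)(C)C)ccc1O[Si](C)(C)C
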